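The constants used here are those of an exercise; the rest is arithmetic.

I read epsilon, delta and alpha at 40 min, so the question is what that clock is worth against the fork between the two mirror-image substrates.

| setting | epsilon | delta | alpha |
|---|---|---|---|
| left-handed substrate | 0.80 M | 0.80 M | 0.80 M |
| reagent | 1.60 M | 1.60 M | 1.60 M |
| free catalyst | 4.4 mM | 4.4 mM | 4.4 mM |
| right-handed substrate | 0.80 M | 0.80 M | 0.80 M |
| temperature | 70 °C | 90 °C |  |
| time | 40 min | 40 min | 40 min |
| remark |  |  | at 90 °C until 20 min, from then on at 70 °C |

    reagent + free catalyst + right-handed substrate → free catalyst + right-handed product (k1 = 2.71 /M²/min, Ea1 = 51.0 kJ/mol)
    reagent + free catalyst + left-handed substrate → free catalyst + left-handed product (k2 = 7.60 /M²/min, Ea2 = 38.0 kJ/mol)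
    reagent + free catalyst → spent catalyst (k3 = 0.00213 /M/min, Ea3 = 87.0 kJ/mol)
    (constants at 90 °C)

- free catalyst is single-handed; left-handed substrate and right-handed substrate are mirror images of each other, charged as a racemate, each of them at the stated concentration
- the constants hold at 90 °C; other temperatures follow from the activation energies

* which flask leads in amount of left-handed product, in percent of the left-handed substrate and right-handed substrate together charged ("all alike" within 1.5 percentage points) (epsilon / delta / alpha / all alike)
* how much left-handed product is there at the end, in percent of the left-handed substrate and right-handed substrate together charged: epsilon
* how much left-handed product is there at the end, in percent of the left-handed substrate and right-handed substrate together charged: delta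
* how much left-handed product is there at the end, in percent of the left-handed substrate and right-handed substrate together charged: alpha

I turn the question round: what would have to be true for epsilon, the colder flask, to lead? I follow one molecule. A left-handed and a right-handed substrate molecule meet the same c(reagent) and c(free catalyst), so these cancel from their odds. What stays is the selectivity factor s, the ratio of the left-handed constant to the right-handed one:

s = 2.80 at 90 °C, s = 3.60 at 70 °C

part left of left-handed substrate = (part left of right-handed substrate)^s

This rule holds at constant temperature, however c(reagent) and c(free catalyst) fall. At equal conversion, then, epsilon has the better fork, with s larger than delta's. But the flasks are compared at equal time, and the left-handed step runs 2.08 times as fast at 90 °C as at 70 °C. So I look at two ways out for epsilon: free catalyst dying early in delta, and both flasks nearing the ceiling of half the charge. I take the lifetimes at full charge: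

left-handed substrate, epsilon: 1/(k c(reagent) c(free catalyst)) = 38.9 min

left-handed substrate, delta: 18.7 min

free catalyst, delta: 1/(k c(reagent)) = 293 min

Epsilon's run is about one lifetime, so its bound is 32.1 %, against 44.1 % for delta. Those are upper bounds, reckoned at the charged c(reagent) and c(free catalyst), and c(reagent) falls in both flasks. The lifetime of free catalyst in delta is longer than the run. I commit to delta, and my reckoning stops at these bounds.

The forecast also names delta, with 27.4 % for epsilon, 36.5 % for delta and 32.8 % for alpha, holding that “the hottest flask converts the most left-handed substrate despite its poorer selectivity”.

The simulation gives delta, with 27.4 %, 36.5 % and 32.8 %, so the forecast holds within tolerance. At 400 min the three stand at 48.6 %, 49.4 % and 48.5 %. In epsilon at 40.0 min, 80 % of the right-handed substrate is left, and the rule with s gives 45.3 % of the left-handed substrate, where the flask shows 45 %. The neighbouring flask is epsilon read at 15 min: 91 % of the right-handed substrate is left, so the rule gives 70.9 % of the left-handed substrate and 14.6 % left-handed product. That flask shows 71 % and 14.6 %.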